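**Retrosynthetic overview**
1. The target comes from its C8=C9 alkene by α-face epoxidation, and the C6 ester from acylation of the 4β,6α-diol of the 8-daucene skeleton.
2. The cycloheptene is closed last among the carbocycles. C8–C9 and C6–C7 form in one operation, when the isopropenyl unit of prop-1-en-2-ylboronic acid is inserted between a C9 diazo carbon (from a tosylhydrazone) and the C6 aldehyde.
3. Enabling feature: the homoallylic array O–C6–C7H2–C8(CH3)=C9 of the seven-membered ring (the oxirane is its masked alkene). Its ends C6 and C9 sit on arms attached to the trans-vicinal ring carbons C5 and C1 of the cyclopentane, so direct C6–C9 closure would give a strained trans-bicyclo[3.3.0]octane.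
4. The cyclopentane (C1–C5, with C6 exocyclic) comes from Wolff ring contraction of a cyclohexanone. Its quaternary C1 is set by axial conjugate allylation of an enone made from (S)-terpinen-4-ol, which supplies C4.
5. Ring order: six-membered carbocycle (chiral pool), then cyclopentane (ring contraction), then cycloheptene (key step), then oxirane.

Key step: step 11

Remark: daucane numbering is used (C1 methyl-bearing ring-fusion carbon, C4 carbinol carbon with isopropyl, C5 ring-fusion CH, C6 ester carbinol, C7 CH2, C8 and C9 oxirane carbons, C10 CH2; β is the face of the C1 methyl). (S)-(+)-terpinen-4-ol of high enantiomeric purity is taken as commercially available.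

Step 1
Reactants: 1 (S)-(+)-terpinen-4-ol
Product: 2 (S)-terpinen-4-ol tert-butyldimethylsilyl ether
Conditions: TBSOTf, 2,6-lutidine, CH2Cl2, 0 °C to rt
Reagents that add atoms: tert-butyldimethylsilyl trifluoromethanesulfonate, CC(C)(C)[Si](C)(C)OS(=O)(=O)C(F)(F)F
Why: Silyl triflate silylation of the hindered tertiary alcohol protects the future C4 oxygen; no stereocenter is made, C4 of the target is carried in from 1.

Step 2
Reactants: 2 silyl ether
Product: 3 4-(tert-butyldimethylsilyloxy)-1-methyl-4-(propan-2-yl)-7-oxabicyclo[4.1.0]heptane (both oxirane faces)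
Conditions: mCPBA, NaHCO3, CH2Cl2, 0 °C
Reagents that add atoms: 3-chloroperoxybenzoic acid, OOC(=O)c1cccc(Cl)c1
Why: Prilezhaev epoxidation of the trisubstituted alkene; the oxirane face does not matter because both oxirane carbons become trigonal in steps 3 and 4.

Step 3
Reactants: 3 epoxide
Product: 6 4-(tert-butyldimethylsilyloxy)-1-methyl-4-(propan-2-yl)cyclohex-2-en-1-ol (C1 epimers), via hydroxy selenide 4 (not isolated), via selenoxide 5 (not isolated)
Conditions: (PhSe)2, NaBH4, EtOH, 78 °C; then THF, 30% H2O2, 0 °C to rt
Reagents that add atoms: diphenyl diselenide, c1ccccc1[Se][Se]c1ccccc1 (selenium kept only in 4 and 5); hydrogen peroxide, OO (oxygen kept only in 5)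
Why: The selenolate should open the epoxide at its secondary carbon (SN2), and selenoxide syn-elimination, which can only run away from the carbinol carbon, should give the transposed tertiary allylic alcohol (epoxide to allylic alcohol conversion).

Step 4
Reactants: 6 tertiary allylic alcohol
Product: 7 (R)-6-(tert-butyldimethylsilyloxy)-3-methyl-6-(propan-2-yl)cyclohex-2-en-1-one
Conditions: pyridinium chlorochromate (C5H5NH)[CrO3Cl], 4 Å molecular sieves, CH2Cl2, rt
Reagents that add atoms: pyridinium chlorochromate, [O-][Cr](=O)(=O)Cl.c1cc[nH+]cc1 (the carbonyl oxygen is delivered from chromium, the original hydroxyl oxygen leaves with it)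
Why: Babler–Dauben oxidative 1,3-transposition of a tertiary allylic alcohol should give the β-methyl enone; the silylated tertiary alcohol cannot take part.

Step 5
Reactants: 7 enone; 8 allyltrimethylsilane
Product: 9 (2R,5R)-5-allyl-2-(tert-butyldimethylsilyloxy)-5-methyl-2-(propan-2-yl)cyclohexan-1-one (allyl cis to isopropyl)
Conditions: 8, TiCl4, CH2Cl2, −78 °C; then H2O
Reagents that add atoms: 8 allyltrimethylsilane, C=CC[Si](C)(C)C
Why: Hosomi–Sakurai conjugate allylation should set the quaternary C1 by antiparallel (axial) attack on the half-chair that holds isopropyl pseudo-equatorial and the non-chelating silyloxy group pseudo-axial, which puts allyl trans to the silyloxy group and cis to isopropyl.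

Step 6
Reactants: 9 ketone
Product: 11 3-allyl-2-diazo-6-(tert-butyldimethylsilyloxy)-3-methyl-6-(propan-2-yl)cyclohexan-1-one, via trifluoroacetyl ketone 10 (not isolated)
Conditions: LiN(SiMe3)2, THF, −78 °C; CF3CO2CH2CF3; then CH3SO2N3, Et3N, H2O, MeCN, rt
Reagents that add atoms: methanesulfonyl azide, CS(=O)(=O)N=[N+]=[N-]; 2,2,2-trifluoroethyl trifluoroacetate, FC(F)(F)COC(=O)C(F)(F)F (atoms kept only in 10)
Why: Deacylative Regitz diazo transfer should work because the only enolizable position (the CH2 between the carbonyl and the quaternary carbon) is trifluoroacetylated and the activated 1,3-dicarbonyl 10 then takes the diazo group with loss of the trifluoroacetyl group.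

Step 7
Reactants: 11 diazo ketone
Product: 14 methyl (1R,2R,5R)-2-allyl-5-(tert-butyldimethylsilyloxy)-2-methyl-5-(propan-2-yl)cyclopentane-1-carboxylate, via ketene 12 (not isolated), via epimeric ester mixture 13 (not isolated)
Conditions: hν (Hg lamp, Pyrex), CH3OH, rt; then NaOCH3 (cat.), CH3OH, rt
Reagents that add atoms: methanol, CO
Why: Photochemical Wolff rearrangement of the s-cis-locked cyclic diazo ketone should contract the ring by migration of the silyloxy-bearing carbon with retention; methanol traps ketene 12, and methoxide equilibration should place the ester at C5 trans to isopropyl and allyl (cis to silyloxy and methyl), the less crowded epimer.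

Step 8
Reactants: 14 methyl ester
Product: 15 (1R,2R,5R)-2-allyl-5-(tert-butyldimethylsilyloxy)-2-methyl-5-(propan-2-yl)cyclopentane-1-carbaldehyde
Conditions: (i-Bu)2AlH, CH2Cl2, −78 °C; then aq. potassium sodium tartrate (KNaC4H4O6)
Reagents that add atoms: none
Why: Partial reduction of a hindered methyl ester by (i-Bu)2AlH should stop at the aldehyde oxidation level at −78 °C and leave C5 untouched.

Step 9
Reactants: 15 aldehyde
Product: 17 (1R,2R,5R)-5-(tert-butyldimethylsilyloxy)-2-methyl-2-(2-oxoethyl)-5-(propan-2-yl)cyclopentane-1-carbaldehyde, via ozonide 16 (not isolated)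
Conditions: O3, CH2Cl2, −78 °C; then PPh3, −78 °C to rt
Reagents that add atoms: ozone, [O-][O+]=O
Why: Ozonolysis of the terminal alkene with reductive work-up should unveil the C9 aldehyde; the silyl ether and the hindered C6 aldehyde are inert at −78 °C.

Step 10
Reactants: 17 dialdehyde; 18 4-methylbenzenesulfonohydrazide
Product: 19 mono-(E)-tosylhydrazone of 17 at the 2-oxoethyl arm (C9), C6 aldehyde free
Conditions: 18 (1.0 equiv), THF, 0 °C
Reagents that add atoms: 18 4-methylbenzenesulfonohydrazide, Cc1ccc(cc1)S(=O)(=O)NN
Why: Hydrazone condensation should be chemoselective for the unhindered CH2CHO group, because the C6 aldehyde sits on a carbon flanked by two fully substituted carbons.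

Step 11
Reactants: 19 aldehyde tosylhydrazone; 20 prop-1-en-2-ylboronic acid
Product: 24 4-O-tert-butyldimethylsilyl ether of the 8-daucene-4β,6α-diol (trans-fused, 1β-methyl, 5α-H, 6α-OH, C8=C9), via diazoalkane 21 (not isolated), via allylboronic acid 22 (not isolated), via borate 23 (not isolated)
Conditions: K2CO3 (2 equiv), 20 (3 equiv), 1,4-dioxane (0.01 M), 100 °C; then H2O
Reagents that add atoms: 20 prop-1-en-2-ylboronic acid, CC(=C)B(O)O
Why: Proposed new method: base and heat should convert the tosylhydrazone into the C9 diazoalkane 21, whose carbon binds the boron of 20 and triggers a 1,2-shift of the isopropenyl group with loss of N2 (C8–C9 bond), giving the α-substituted allylboronic acid 22, which adds through its γ-carbon C7 to the C6 aldehyde (C6–C7 bond) and thereby moves the double bond to C8=C9. The closest known chemistry is the metal-free Barluenga–Valdés coupling of tosylhydrazones with alkenylboronic acids, together with the trapping of the transient allylboronic acids by external aldehydes; new here is the internal aldehyde trap that closes a ring. The cycloheptene is closed by a ring-closing allylboration (SE2′ at C7) through a boat-shaped six-membered B–O=C6···C7=C8–C9 transition state bridged by the C10–C1–C5 tether (a bicyclo[3.2.2] array), which also enforces the cis ring alkene. The only new stereocenter, C6, is set by the face on which the B–O bridge lies: on the α face it passes the axial C5–H, on the β face it would meet the axial C1 methyl, so the 6α-alcohol is expected, and the C9 epimer of 22 that cannot reach this geometry may be returned by a reversible 1,3-borotropic shift. The step needs ring closure to beat bimolecular allylation and protodeboronation; this is served by the slow thermal release of 21 (low stationary concentration of 22), by high dilution, and by the trans arrangement of the arms on C1 and C5, which makes the competing C6–C9 closure a strained trans-bicyclo[3.3.0]octane.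

Step 12
Reactants: 24 silyl ether
Product: 25 8-daucene-4β,6α-diol (jaeschkeanadiol-type diol)
Conditions: HF·pyridine, THF/pyridine, 0 °C to rt
Reagents that add atoms: none
Why: Fluoride cleavage of the tertiary silyl ether under buffered conditions should leave the alkene and both alcohols intact.

Step 13
Reactants: 25 diol; 26 3,4-dimethoxybenzoyl chloride
Product: 27 6-O-(3,4-dimethoxybenzoyl) ester of diol 25
Conditions: 26, Et3N, DMAP (cat.), CH2Cl2, 0 °C to rt
Reagents that add atoms: 26 3,4-dimethoxybenzoyl chloride, COc1ccc(C(=O)Cl)cc1OC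
Why: DMAP-catalysed acylation should be selective for the secondary C6 hydroxyl because the tertiary C4 hydroxyl is too hindered to be acylated.

Step 14
Reactants: 27 alkene ester
Product: 28 target, 8α,9α-epoxide of 27
Conditions: mCPBA, NaHCO3, CH2Cl2, 0 °C
Reagents that add atoms: 3-chloroperoxybenzoic acid, OOC(=O)c1cccc(Cl)c1
Why: Prilezhaev epoxidation should set C8 and C9 by peracid approach to the α face, anti to the axial C1 methyl that shields the β face of the trisubstituted alkene.

**Compound list**
1 | (S)-(+)-terpinen-4-ol, (S)-4-methyl-1-(propan-2-yl)cyclohex-3-en-1-ol | CC1=CC[C@](O)(C(C)C)CC1 | starting material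
2 | (S)-terpinen-4-ol tert-butyldimethylsilyl ether | CC1=CC[C@](O[Si](C)(C)C(C)(C)C)(C(C)C)CC1 | intermediate
3 | 4-(tert-butyldimethylsilyloxy)-1-methyl-4-(propan-2-yl)-7-oxabicyclo[4.1.0]heptane, both oxirane faces, C4 as in 2 | CC12OC1C[C@](O[Si](C)(C)C(C)(C)C)(C(C)C)CC2 | intermediate
4 | 4-(tert-butyldimethylsilyloxy)-1-methyl-2-(phenylselanyl)-4-(propan-2-yl)cyclohexan-1-ol | CC1(O)C([Se]c2ccccc2)C[C@](O[Si](C)(C)C(C)(C)C)(C(C)C)CC1 | intermediate
5 | selenoxide of 4 | CC1(O)C([Se](=O)c2ccccc2)C[C@](O[Si](C)(C)C(C)(C)C)(C(C)C)CC1 | intermediate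
6 | 4-(tert-butyldimethylsilyloxy)-1-methyl-4-(propan-2-yl)cyclohex-2-en-1-ol, C1 epimers | CC1(O)C=C[C@](O[Si](C)(C)C(C)(C)C)(C(C)C)CC1 | intermediate
7 | (R)-6-(tert-butyldimethylsilyloxy)-3-methyl-6-(propan-2-yl)cyclohex-2-en-1-one | CC1=CC(=O)[C@](O[Si](C)(C)C(C)(C)C)(C(C)C)CC1 | intermediate
8 | allyltrimethylsilane | C=CC[Si](C)(C)C | starting material
9 | (2R,5R)-5-allyl-2-(tert-butyldimethylsilyloxy)-5-methyl-2-(propan-2-yl)cyclohexan-1-one, allyl cis to isopropyl | C=CC[C@@]1(C)CC[C@@](O[Si](C)(C)C(C)(C)C)(C(C)C)C(=O)C1 | intermediate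
10 | 2-trifluoroacetyl derivative of 9 (at the CH2 between carbonyl and quaternary carbon) | C=CC[C@@]1(C)CC[C@@](O[Si](C)(C)C(C)(C)C)(C(C)C)C(=O)C1C(=O)C(F)(F)F | intermediate
11 | 3-allyl-2-diazo-6-(tert-butyldimethylsilyloxy)-3-methyl-6-(propan-2-yl)cyclohexan-1-one | C=CC[C@@]1(C)CC[C@@](O[Si](C)(C)C(C)(C)C)(C(C)C)C(=O)C1=[N+]=[N-] | intermediate
12 | ring-contracted ketene, [2-allyl-5-(tert-butyldimethylsilyloxy)-2-methyl-5-(propan-2-yl)cyclopentylidene]methanone | C=CC[C@@]1(C)CC[C@@](O[Si](C)(C)C(C)(C)C)(C(C)C)C1=C=O | intermediate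
13 | methyl 2-allyl-5-(tert-butyldimethylsilyloxy)-2-methyl-5-(propan-2-yl)cyclopentane-1-carboxylate, both configurations at ring C1 | C=CC[C@@]1(C)CC[C@@](O[Si](C)(C)C(C)(C)C)(C(C)C)C1C(=O)OC | intermediate
14 | methyl (1R,2R,5R)-2-allyl-5-(tert-butyldimethylsilyloxy)-2-methyl-5-(propan-2-yl)cyclopentane-1-carboxylate (ester cis to silyloxy and methyl) | C=CC[C@@]1(C)CC[C@@](O[Si](C)(C)C(C)(C)C)(C(C)C)[C@@H]1C(=O)OC | intermediate
15 | (1R,2R,5R)-2-allyl-5-(tert-butyldimethylsilyloxy)-2-methyl-5-(propan-2-yl)cyclopentane-1-carbaldehyde | C=CC[C@@]1(C)CC[C@@](O[Si](C)(C)C(C)(C)C)(C(C)C)[C@@H]1C=O | intermediate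
16 | secondary ozonide (1,2,4-trioxolane) of the allyl group of 15 | C1OOC(O1)C[C@@]1(C)CC[C@@](O[Si](C)(C)C(C)(C)C)(C(C)C)[C@@H]1C=O | intermediate
17 | (1R,2R,5R)-5-(tert-butyldimethylsilyloxy)-2-methyl-2-(2-oxoethyl)-5-(propan-2-yl)cyclopentane-1-carbaldehyde | O=CC[C@@]1(C)CC[C@@](O[Si](C)(C)C(C)(C)C)(C(C)C)[C@@H]1C=O | intermediate
18 | 4-methylbenzenesulfonohydrazide | Cc1ccc(cc1)S(=O)(=O)NN | starting material
19 | (E)-tosylhydrazone of the 2-oxoethyl aldehyde of 17 | Cc1ccc(cc1)S(=O)(=O)N/N=C/C[C@@]1(C)CC[C@@](O[Si](C)(C)C(C)(C)C)(C(C)C)[C@@H]1C=O | intermediate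
20 | prop-1-en-2-ylboronic acid | CC(=C)B(O)O | starting material
21 | 2-(2-diazoethyl) analogue of 17 (C9 diazoalkane) | [N-]=[N+]=CC[C@@]1(C)CC[C@@](O[Si](C)(C)C(C)(C)C)(C(C)C)[C@@H]1C=O | intermediate
22 | α-substituted allylboronic acid (boron on C9, either configuration) | C=C(C)C(B(O)O)C[C@@]1(C)CC[C@@](O[Si](C)(C)C(C)(C)C)(C(C)C)[C@@H]1C=O | intermediate
23 | O6-dihydroxyboryl derivative (borate) of 24 | OB(O)O[C@H]1CC(C)=CC[C@@]2(C)CC[C@@](O[Si](C)(C)C(C)(C)C)(C(C)C)[C@H]12 | intermediate
24 | 4β-(tert-butyldimethylsilyloxy)-8-daucen-6α-ol (trans-fused, 1β-methyl, 5α-H, 4α-isopropyl) | O[C@H]1CC(C)=CC[C@@]2(C)CC[C@@](O[Si](C)(C)C(C)(C)C)(C(C)C)[C@H]12 | intermediate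
25 | 8-daucene-4β,6α-diol (jaeschkeanadiol-type diol) | O[C@H]1CC(C)=CC[C@@]2(C)CC[C@@](O)(C(C)C)[C@H]12 | intermediate
26 | 3,4-dimethoxybenzoyl chloride | COc1ccc(C(=O)Cl)cc1OC | starting material
27 | 4β-hydroxy-8-daucen-6α-yl 3,4-dimethoxybenzoate | COc1ccc(C(=O)O[C@H]2CC(C)=CC[C@@]3(C)CC[C@@](O)(C(C)C)[C@H]23)cc1OC | intermediate
28 | 8α,9α-epoxy-4β-hydroxydaucan-6α-yl 3,4-dimethoxybenzoate (CNP0251065.1) | COc1ccc(C(=O)O[C@H]2C[C@@]3(C)O[C@H]3C[C@@]3(C)CC[C@@](O)(C(C)C)[C@H]23)cc1OC | target

Total step count: 14. Longest linear sequence: 14 steps (from 1).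

**Steps most likely to fail**

Step 11 (proposed new method). The risk is that bimolecular allylation, protodeboronation of the allylboronic acid or its 1,3-borotropic shift outrun the strained ring-closing allylboration, or that C6 is formed without facial control. The fallback uses known chemistry and sets out from aldehyde 15. Reagent-controlled methallylation of the C6 aldehyde (B-methallyldiisopinocampheylborane of the antipode matched to the 6α-alcohol, Et2O, −78 °C, then NaBO3 work-up) would give the homoallylic alcohol diene F1. Ring-closing metathesis of its allyl and methallyl groups (second-generation Grubbs catalyst, RuCl2(=CHPh)(PCy3)(H2IMes), CH2Cl2, 40 °C) would close the cycloheptene with loss of ethene and come back to the route at 24.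

Step 5. The risk is poor facial selectivity of the conjugate allylation, for example if titanium chelation of the silyloxy ketone overrides the conformational bias. The fallback sets out from enone 7. 1,2-Addition of allylmagnesium bromide (CeCl3, THF, −78 °C) anti to the pseudo-axial silyloxy group would give the tertiary bis-allylic alcohol F2. Its anionic oxy-Cope rearrangement (KH, 18-crown-6, THF, 0 °C to rt) would pass the allyl group suprafacially from the carbinol carbon to the methyl-bearing alkene carbon and, after protonation of the enolate, come back to the route at 9.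

Step 14. The risk is peracid attack on the β face or low facial selectivity. The fallback sets out from diol 25. Hydroxyl-directed epoxidation (VO(acac)2, t-BuOOH, CH2Cl2, rt), in which the homoallylic 6α-hydroxyl delivers oxygen to the α face, would give the epoxy diol F3. Acylation of its C6 hydroxyl with 26 (Et3N, DMAP, CH2Cl2) would come back to the route at 28.

Further compounds
F1 | step 11 | (S-configured carbinol as in 24) 1-[(1S,2R,5R)-2-allyl-5-(tert-butyldimethylsilyloxy)-2-methyl-5-(propan-2-yl)cyclopentyl]-3-methylbut-3-en-1-ol | C=CC[C@@]1(C)CC[C@@](O[Si](C)(C)C(C)(C)C)(C(C)C)[C@@H]1[C@@H](O)CC(C)=C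
F2 | step 5 | 1-allyl-6-(tert-butyldimethylsilyloxy)-3-methyl-6-(propan-2-yl)cyclohex-2-en-1-ol, allyl cis to isopropyl | CC1=C[C@](O)(CC=C)[C@](O[Si](C)(C)C(C)(C)C)(C(C)C)CC1
F3 | step 14 | 8α,9α-epoxydaucane-4β,6α-diol | O[C@H]2C[C@@]3(C)O[C@H]3C[C@@]3(C)CC[C@@](O)(C(C)C)[C@H]23
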